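**Plan**
Retrosynthesis first cuts the C4 acyl–N bond to a chiral oxazolidinone and the two phenolic O–Si bonds, then, in one operation, the C2–aryl bond to ring A and the C3–CH2 bond to the ring B benzyl group.
The enabling feature: C1–C4 (C1 ester carbon, C2 the CH bearing ring A, C3 the CH bearing the ring B benzyl group, C4 acid carbon) is a fumarate with two different ends, and C2 and C3 each lack exactly one carbon substituent.
Forward, ring B bromide 6, ring A Grignard reagent 8 and fumarate imide 13 are made separately and joined in one flask; the chain stays open and no ring is formed.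
Both stereocentres come from one (R)-4-benzyloxazolidin-2-one: aryl transfer to C2 and benzylation at C3 each occur anti to its benzyl group within magnesium chelates, giving (2S,3R).
Buffered fluoride then frees both phenols before LiOOH removes the auxiliary, so no aryl silyl ether has to survive basic peroxide.

Key step: step 8

Remark: skeleton numbering C1 (ester carbon) to C4 (acid or imide carbon) is used throughout, and the copper reagent is formulated as the 1:1 arylcopper–MgBr2 species.

Step 1
Reactants: 1 4-hydroxybenzaldehyde; 2 prenyl bromide (1-bromo-3-methylbut-2-ene)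
Product: 3 4-hydroxy-3-(3-methylbut-2-en-1-yl)benzaldehyde
Conditions: 10% aq. KOH, rt
Reagents that add atoms: none
Why: Phenoxide C-alkylation: in water the phenoxide oxygen is hydrogen-bonded, so the ambident anion reacts with the allylic bromide at the free ortho carbon (para is blocked by the formyl group), a known direct ortho-prenylation of this aldehyde.

Step 2
Reactants: 3 4-hydroxy-3-(3-methylbut-2-en-1-yl)benzaldehyde
Product: 4 4-(tert-butyldimethylsilyloxy)-3-(3-methylbut-2-en-1-yl)benzaldehyde
Conditions: TBSCl, imidazole, DMF, rt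
Reagents that add atoms: tert-butyldimethylsilyl chloride, CC(C)(C)[Si](C)(C)Cl
Why: Standard imidazole-promoted silylation of a phenol; the aldehyde and the prenyl group are inert.

Step 3
Reactants: 4 4-(tert-butyldimethylsilyloxy)-3-(3-methylbut-2-en-1-yl)benzaldehyde
Product: 5 [4-(tert-butyldimethylsilyloxy)-3-(3-methylbut-2-en-1-yl)phenyl]methanol
Conditions: NaBH4, THF/MeOH, 0 °C
Reagents that add atoms: none
Why: Borohydride reduction of an aryl aldehyde is fast at 0 °C and should leave the aryl silyl ether and the trisubstituted alkene untouched.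

Step 4
Reactants: 5 [4-(tert-butyldimethylsilyloxy)-3-(3-methylbut-2-en-1-yl)phenyl]methanol
Product: 6 4-(tert-butyldimethylsilyloxy)-3-(3-methylbut-2-en-1-yl)benzyl bromide
Conditions: CBr4, PPh3, CH2Cl2, 0 °C; used promptly
Reagents that add atoms: tetrabromomethane, BrC(Br)(Br)Br
Why: The Appel reaction converts the benzylic alcohol to the bromide under neutral conditions, which avoids HBr addition to the prenyl alkene and loss of the silyl ether.

Step 5
Reactants: 7 (4-bromophenoxy)(tert-butyl)dimethylsilane
Product: 8 4-(tert-butyldimethylsilyloxy)phenylmagnesium bromide (THF solution, titrated and used as such)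
Conditions: Mg turnings, cat. I2, THF, 45 °C
Reagents that add atoms: magnesium, [Mg]
Why: Grignard formation by magnesium insertion into the aryl C–Br bond; aryl silyl ethers are stable to arylmagnesium reagents.

Step 6
Reactants: 9 monomethyl fumarate
Product: 10 methyl (E)-4-chloro-4-oxobut-2-enoate
Conditions: (COCl)2, cat. DMF, CH2Cl2, 0 °C to rt; concentrated
Reagents that add atoms: oxalyl chloride, O=C(Cl)C(=O)Cl
Why: Acid chloride formation through the Vilsmeier-type chloroiminium species; the E alkene is the stable geometry and is retained.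

Step 7
Reactants: 11 (R)-4-benzyloxazolidin-2-one; 10 methyl (E)-4-chloro-4-oxobut-2-enoate
Product: 13 methyl (E)-4-[(R)-4-benzyl-2-oxooxazolidin-3-yl]-4-oxobut-2-enoate, via lithium oxazolidinide 12 (not isolated)
Conditions: n-BuLi, THF, −78 °C; then 10, −78 to 0 °C
Reagents that add atoms: none
Why: Evans N-acylation: the lithiated carbamate nitrogen attacks the acid chloride far faster than the ester or the alkene, giving the unsymmetrical fumarate imide.

Step 8
Reactants: 8 4-(tert-butyldimethylsilyloxy)phenylmagnesium bromide; 13 methyl (E)-4-[(R)-4-benzyl-2-oxooxazolidin-3-yl]-4-oxobut-2-enoate; 6 4-(tert-butyldimethylsilyloxy)-3-(3-methylbut-2-en-1-yl)benzyl bromide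
Product: 16 methyl (2S,3R)-4-[(R)-4-benzyl-2-oxooxazolidin-3-yl]-2-[4-(tert-butyldimethylsilyloxy)phenyl]-3-[4-(tert-butyldimethylsilyloxy)-3-(3-methylbut-2-en-1-yl)benzyl]-4-oxobutanoate, via arylcopper 14 (not isolated), via magnesium enolate 15 (not isolated)
Conditions: 8 (1.3 equiv), CuBr·SMe2 (1.3 equiv), THF (no added Me2S), −40 °C; then 13, −78 to −40 °C; then DMPU, 6 (1.8 equiv), −40 to 0 °C; aq. NH4Cl
Reagents that add atoms: none
Why: Transmetalation of 8 to CuBr·SMe2 gives arylcopper 14 (monovalent copper) and MgBr2, whose magnesium chelates both imide carbonyls of 13, holds the enoyl unit s-cis and makes C2, the alkene carbon β to the imide, the electrophilic terminus, so the aryl group is delivered there through a copper–alkene π-complex and reductive elimination. The aryl group enters on the face away from the auxiliary benzyl group, which sets C2 as S and leaves the chelated Z bromomagnesium enolate 15 at C3 as the only enolate. Bromide 6, an electron-rich and therefore fast benzylic electrophile, should alkylate 15 in DMPU-containing THF before proton exchange with the acidic C2–H sets in, again anti to the auxiliary benzyl group, which sets C3 as R (Evans-type enolate alkylation). The closest known reaction type is the tandem organocopper conjugate addition–enolate trapping of N-enoyl oxazolidinones and of N-enoyl sultams; no ring is closed. The step needs regioselectivity (β to the imide, not β to the ester), secured by chelation of the imide alone, and auxiliary control at C3 over the resident C2 centre, secured by the rigid chelate. Me2S is limited to the one equivalent in the copper complex so that it does not consume 6.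

Step 9
Reactants: 16 methyl (2S,3R)-4-[(R)-4-benzyl-2-oxooxazolidin-3-yl]-2-[4-(tert-butyldimethylsilyloxy)phenyl]-3-[4-(tert-butyldimethylsilyloxy)-3-(3-methylbut-2-en-1-yl)benzyl]-4-oxobutanoate
Product: 17 methyl (2S,3R)-4-[(R)-4-benzyl-2-oxooxazolidin-3-yl]-3-[4-hydroxy-3-(3-methylbut-2-en-1-yl)benzyl]-2-(4-hydroxyphenyl)-4-oxobutanoate
Conditions: Bu4NF, AcOH, THF, 0 °C
Reagents that add atoms: none
Why: Fluoride cleaves both aryl silyl ethers quickly through Si–F bond formation, and the acetic acid buffer should keep the medium from epimerizing C2 or opening the imide.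

Step 10
Reactants: 17 methyl (2S,3R)-4-[(R)-4-benzyl-2-oxooxazolidin-3-yl]-3-[4-hydroxy-3-(3-methylbut-2-en-1-yl)benzyl]-2-(4-hydroxyphenyl)-4-oxobutanoate
Product: 19 asperteretal G1, via peroxy acid 18 (not isolated)
Conditions: LiOH·H2O (4 equiv), 30% aq. H2O2, THF/H2O 3:1, 0 °C; then aq. Na2SO3, 0 °C; then 1 M HCl to pH 3
Reagents that add atoms: hydrogen peroxide, OO
Why: Evans LiOOH cleavage: hydroperoxide is more nucleophilic and less basic than hydroxide and attacks the exocyclic imide carbonyl in preference to the hindered α-aryl methyl ester and the ring carbonyl; peroxy acid 18 stays as its non-electrophilic anion and is reduced by sulfite before acidification, so the prenyl alkene should not be epoxidized, and the ring A phenoxide lowers the acidity of C2–H against epimerization.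

**Compound list**
1 | 4-hydroxybenzaldehyde | O=Cc1ccc(O)cc1 | starting material
2 | prenyl bromide (1-bromo-3-methylbut-2-ene) | CC(C)=CCBr | starting material
3 | 4-hydroxy-3-(3-methylbut-2-en-1-yl)benzaldehyde | O=Cc1ccc(O)c(CC=C(C)C)c1 | intermediate
4 | 4-(tert-butyldimethylsilyloxy)-3-(3-methylbut-2-en-1-yl)benzaldehyde | O=Cc1ccc(O[Si](C)(C)C(C)(C)C)c(CC=C(C)C)c1 | intermediate
5 | [4-(tert-butyldimethylsilyloxy)-3-(3-methylbut-2-en-1-yl)phenyl]methanol | OCc1ccc(O[Si](C)(C)C(C)(C)C)c(CC=C(C)C)c1 | intermediate
6 | 4-(tert-butyldimethylsilyloxy)-3-(3-methylbut-2-en-1-yl)benzyl bromide | BrCc1ccc(O[Si](C)(C)C(C)(C)C)c(CC=C(C)C)c1 | intermediate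
7 | (4-bromophenoxy)(tert-butyl)dimethylsilane | Brc1ccc(O[Si](C)(C)C(C)(C)C)cc1 | starting material
8 | 4-(tert-butyldimethylsilyloxy)phenylmagnesium bromide | Br[Mg]c1ccc(O[Si](C)(C)C(C)(C)C)cc1 | intermediate
9 | monomethyl fumarate | COC(=O)/C=C/C(=O)O | starting material
10 | methyl (E)-4-chloro-4-oxobut-2-enoate | COC(=O)/C=C/C(=O)Cl | intermediate
11 | (R)-4-benzyloxazolidin-2-one | O=C1N[C@H](Cc2ccccc2)CO1 | starting material
12 | lithium (R)-4-benzyl-2-oxooxazolidin-3-ide (not isolated) | [Li]N1[C@H](Cc2ccccc2)COC1=O | intermediate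
13 | methyl (E)-4-[(R)-4-benzyl-2-oxooxazolidin-3-yl]-4-oxobut-2-enoate | COC(=O)/C=C/C(=O)N1[C@H](Cc2ccccc2)COC1=O | intermediate
14 | 4-(tert-butyldimethylsilyloxy)phenylcopper, as its MgBr2 complex (not isolated) | [Cu]c1ccc(O[Si](C)(C)C(C)(C)C)cc1 | intermediate
15 | bromomagnesium Z enolate of methyl (S)-4-[(R)-4-benzyl-2-oxooxazolidin-3-yl]-2-[4-(tert-butyldimethylsilyloxy)phenyl]-4-oxobutanoate (not isolated) | COC(=O)[C@H](c1ccc(O[Si](C)(C)C(C)(C)C)cc1)/C=C(\O[Mg]Br)N1[C@H](Cc2ccccc2)COC1=O | intermediate
16 | methyl (2S,3R)-4-[(R)-4-benzyl-2-oxooxazolidin-3-yl]-2-[4-(tert-butyldimethylsilyloxy)phenyl]-3-[4-(tert-butyldimethylsilyloxy)-3-(3-methylbut-2-en-1-yl)benzyl]-4-oxobutanoate | COC(=O)[C@H](c1ccc(O[Si](C)(C)C(C)(C)C)cc1)[C@@H](Cc1ccc(O[Si](C)(C)C(C)(C)C)c(CC=C(C)C)c1)C(=O)N1[C@H](Cc2ccccc2)COC1=O | intermediate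
17 | methyl (2S,3R)-4-[(R)-4-benzyl-2-oxooxazolidin-3-yl]-3-[4-hydroxy-3-(3-methylbut-2-en-1-yl)benzyl]-2-(4-hydroxyphenyl)-4-oxobutanoate | COC(=O)[C@H](c1ccc(O)cc1)[C@@H](Cc1ccc(O)c(CC=C(C)C)c1)C(=O)N1[C@H](Cc2ccccc2)COC1=O | intermediate
18 | C4 peroxy acid of 19, (2S,3R) in skeleton numbering (not isolated) | COC(=O)[C@H](c1ccc(O)cc1)[C@@H](Cc1ccc(O)c(CC=C(C)C)c1)C(=O)OO | intermediate
19 | asperteretal G1, 1-methyl hydrogen (2S,3R)-2-(4-hydroxyphenyl)-3-[4-hydroxy-3-(3-methylbut-2-en-1-yl)benzyl]butanedioate | COC(=O)[C@H](c1ccc(O)cc1)[C@@H](Cc1ccc(O)c(CC=C(C)C)c1)C(=O)O | target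

**Count**
Total steps: 10. Longest linear sequence: 7 steps (steps 1, 2, 3, 4, 8, 9, 10 from 4-hydroxybenzaldehyde).

**Steps most likely to fail**

Step 8. Several processes may interfere:
- C-alkylation of the bromomagnesium enolate may be slow, so that proton transfer from C2–H (scrambling C2), O-alkylation, or sulfonium formation between the bromide and Me2S compete.
- DMPU may loosen the chelate and erode facial control at C3, which has to override the resident C2 centre.

The fallback separates the two bond formations and sets out from 13. Conjugate addition of 8 with CuBr·SMe2 in THF at −78 to −40 °C is quenched with aq. NH4Cl to give the conjugate adduct methyl (S)-4-[(R)-4-benzyl-2-oxooxazolidin-3-yl]-2-[4-(tert-butyldimethylsilyloxy)phenyl]-4-oxobutanoate F1. Kinetic deprotonation of the chelating imide CH2 with NaN(SiMe3)2 in THF at −78 °C, followed by 6, gives the more reactive sodium Z enolate alkylation without polar additive and comes back to the route at 16.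

Step 10. Hydroperoxide or hydroxide may attack the methyl ester or the ring carbonyl of the hindered imide, and the transient peroxy acid may oxidize the prenyl alkene. The fallback avoids peroxide altogether and sets out from 16. BnSLi (from BnSH and n-BuLi, THF, 0 °C) should cleave only the exocyclic imide carbonyl to give the thioester methyl (2S,3R)-4-(benzylsulfanyl)-2-[4-(tert-butyldimethylsilyloxy)phenyl]-3-[4-(tert-butyldimethylsilyloxy)-3-(3-methylbut-2-en-1-yl)benzyl]-4-oxobutanoate F2. Bu4NF/AcOH in THF then gives methyl (2S,3R)-4-(benzylsulfanyl)-3-[4-hydroxy-3-(3-methylbut-2-en-1-yl)benzyl]-2-(4-hydroxyphenyl)-4-oxobutanoate F3. Thiophilic hydrolysis with AgNO3 and 2,6-lutidine in aqueous THF leaves the methyl ester alone and comes back to the route at 19.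

Step 1. O-alkylation and double C-prenylation may outrun the single ortho C-alkylation and make isolation of 3 inefficient. The fallback builds the prenyl group by rearrangement and metathesis and sets out from 1. Allyl bromide and K2CO3 in acetone give 4-(allyloxy)benzaldehyde F4. Aromatic Claisen rearrangement in N,N-diethylaniline at about 200 °C gives 3-allyl-4-hydroxybenzaldehyde F5. TBSCl and imidazole give 3-allyl-4-(tert-butyldimethylsilyloxy)benzaldehyde F6. Cross-metathesis with excess 2-methylbut-2-ene and the second-generation Grubbs catalyst in CH2Cl2 at 40 °C converts allyl into prenyl and comes back to the route at 4, so step 2 is also bypassed.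

**Further compounds**
F1 | step 8 | methyl (S)-4-[(R)-4-benzyl-2-oxooxazolidin-3-yl]-2-[4-(tert-butyldimethylsilyloxy)phenyl]-4-oxobutanoate | COC(=O)[C@H](c1ccc(O[Si](C)(C)C(C)(C)C)cc1)CC(=O)N1[C@H](Cc2ccccc2)COC1=O
F2 | step 10 | methyl (2S,3R)-4-(benzylsulfanyl)-2-[4-(tert-butyldimethylsilyloxy)phenyl]-3-[4-(tert-butyldimethylsilyloxy)-3-(3-methylbut-2-en-1-yl)benzyl]-4-oxobutanoate | COC(=O)[C@H](c1ccc(O[Si](C)(C)C(C)(C)C)cc1)[C@@H](Cc1ccc(O[Si](C)(C)C(C)(C)C)c(CC=C(C)C)c1)C(=O)SCc1ccccc1
F3 | step 10 | methyl (2S,3R)-4-(benzylsulfanyl)-3-[4-hydroxy-3-(3-methylbut-2-en-1-yl)benzyl]-2-(4-hydroxyphenyl)-4-oxobutanoate | COC(=O)[C@H](c1ccc(O)cc1)[C@@H](Cc1ccc(O)c(CC=C(C)C)c1)C(=O)SCc1ccccc1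
F4 | step 1 | 4-(allyloxy)benzaldehyde | C=CCOc1ccc(C=O)cc1
F5 | step 1 | 3-allyl-4-hydroxybenzaldehyde | C=CCc1cc(C=O)ccc1O
F6 | step 1 | 3-allyl-4-(tert-butyldimethylsilyloxy)benzaldehyde | C=CCc1cc(C=O)ccc1O[Si](C)(C)C(C)(C)C
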